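The vessel is closed, stirred and held at constant temperature, and the flask asked about is Tuesday's own, followed past its last reading.

| flask | starting material | reagent | temperature | remark | time |
|---|---|---|---|---|---|
| Tuesday's | 1 M | 1.5 M | 110 °C | the very flask that is asked about, followed so far |  |
| Monday's | 1 M | 3 M | 116 °C | run made earlier |  |
| flask | 1.0 M | 1.50 M | 110 °C |  | 80 min |

| run | time / min | target / % | starting material / % |
|---|---|---|---|
| Tuesday's | 8.00 | 13 | 51 |
| Tuesday's | 15.0 | 8 | 47 |
| Tuesday's | 25.0 | 7 | 39 |
| Tuesday's | 30.0 | 6 | 38 |
| Tuesday's | 40.0 | 9 | 40 |
| Tuesday's | 50.0 | 8 | 40 |
| Monday's | 0.500 | 21 | 65 |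
| Monday's | 0.833 | 23 | 55 |
| Monday's | 1.33 | 22 | 48 |
| Monday's | 2.00 | 21 | 41 |
| Monday's | 4.00 | 15 | 31 |
| Monday's | 6.00 | 13 | 27 |

(readings scatter by 1.5 percentage points)

- teal: at 80 min raise the temperature by 20 K, then wait 2.5 h
- ochre: at 80 min take out 90 % of the target then present, then wait 2.5 h
- red: change nothing and wait 2.5 h more

- target that was removed still counts
- a reading of starting material is of its free form alone

1. target, in percent of the starting material first charged, at 80 min
2. the option that brings most further target ("none" if no option brings more than 2 percentage points) (teal / ochre / red / none)
3. target present, with what was taken out counted in, in percent of the starting material first charged, after teal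
4. target present, with what was taken out counted in, in percent of the starting material first charged, after red

**Has Tuesday's flask stopped?** I think so. From 25.0 min on, its readings scatter about 7.50 % target and 39.2 % starting material without a trend. So I commit to 7.50 % now and after red.

**Where is the rest?** 53.3 % of the charge stands in neither column, so there is an unseen form. I assume each starting material lost took one reagent with it, which leaves Tuesday's flask 0.892 M free reagent.

**Perhaps the reagent simply died?** Test it. On Tuesday's plateau, 0.214 /M is the standing quotient, c(target) divided by c(starting material) times c(reagent), free amounts, which the trade calls an equilibrium constant. Monday's last reading gives 0.212 /M, although its target over starting material is 0.481 against Tuesday's 0.191. Monday's run was warmer and still moving, so this is a check and no proof, but it points to a balance.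

**Then ochre?** Yes. Taking out 6.8 percentage points lowers the quotient, so target should re-form. Suppose the unseen form gives nothing back and free starting material and reagent each stand lower by the removed amount. My estimate of the gain from the quotient is then about 5 points, more than the 2 points asked.

**And teal?** Monday's warmer run shows the same quotient within scatter, so the sign stays open. For teal I enter 7.50 % with that doubt.

The forecast, made from the same runs, gives 7.7 % now, 7.8 % after red, 8.5 % after teal, and ochre, since removal “lets the pool refill it”, for about 6 points. Its figure for now stands slightly above mine.

The flask gives 8.43 % at 80.0 min, 8.43 % after red and 4.96 % after teal. Ochre brings 6.9 points, teal −3.5 points, so ochre holds.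

    starting material + reagent ⇌ isomer of the product (K = 1.30 /M, k = 0.00165 /M/s, Ea = 74.0 kJ/mol, ΔH = 18.0 kJ/mol)
    starting material + reagent ⇌ target (K = 0.220 /M, k = 0.00290 /M/s, Ea = 65.0 kJ/mol, ΔH = −25.0 kJ/mol)
    (constants at 110 °C)

The unseen form is the isomer of the product. Now take the neighbouring flask, charged with 1.7 M starting material. After 80.0 min it keeps 50.2 % of its starting material and 43.5 % of its reagent free, and these with the quotient read on Tuesday, 0.214 /M, give 7.02 % target. That neighbouring flask holds 7.21 %.

The runs were generated by integration for substances that don't exist, noise included.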